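The data were generated by integration with constants of no real substance; scatter was added.

1.38% of the left-handed substrate charged: that is the catalyst loading the impurity costs in each of these runs. We call it the toll, meaning the impurity as a fraction of the left-handed substrate charged, taken one for one off the loading of free catalyst, which leaves the working loading (catalyst poisoning).

| flask | left-handed substrate | right-handed substrate | partner | free catalyst | racemization catalyst | impurity | remark | time |
|---|---|---|---|---|---|---|---|---|
| gamma | 0.050 M | 0.050 M | 2.7 equiv | 5 mol% | 0.1 mol% | 0.69 mM | run made earlier |  |
| beta | 0.050 M | 0.050 M | 6 equiv | 5 mol% | 0.1 mol% | 0.69 mM | run made earlier |  |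
| eta | 0.050 M | 0.050 M | 4 equiv | 2.5 mol% | 0.1 mol% | 0.69 mM | run made earlier |  |
| flask | 0.050 M | 0.050 M | 4.00 equiv | 5 mol% | 0.1 mol% | 0.69 mM |  | 80 min |

- gamma (time / min: left-handed product / %, right-handed product / %): 5.00: 10.6, 0; 10.0: 18.0, 0.7; 20.0: 26.9, 0.9; 30.0: 35.2, 1.6; 60.0: 45.4, 1.9
- beta (time / min: left-handed product / %, right-handed product / %): 5.00: 21.0, 1.8; 10.0: 29.9, 1.1; 20.0: 42.4, 3.8; 30.0: 46.6, 1.4; 60.0: 51.7, 7.8
- eta (time / min: left-handed product / %, right-handed product / %): 5.00: 5.2, 1.0; 10.0: 10.0, 0; 20.0: 16.9, 1.6; 30.0: 22.4, 0.3; 60.0: 35.1, 2.5

(scatter of a reading: 1 percentage point)

- free catalyst is single-handed; left-handed substrate and right-handed substrate are mirror images of each other, charged as a racemate, each of them at the stated concentration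
- candidate steps: free catalyst + impurity -> spent catalyst; partner + free catalyst + left-handed substrate -> free catalyst + left-handed product; partner + free catalyst + right-handed substrate -> free catalyst + right-handed product; 2 racemization catalyst <-> resting dimer; left-handed substrate + racemization catalyst <-> right-handed substrate + racemization catalyst
- an excess is the difference of the two amounts in percent of their sum
- an excess is below zero if the other one leads

- left-handed product and right-handed product together, in percent of the left-handed substrate and right-handed substrate charged together, at 80 min
- excess of left-handed product over right-handed product in the product at 80 min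
- whether the exchange between left-handed substrate and right-handed substrate keeps pace with the reaction: how far the product's excess at 80 min gets from its value without exchange to its value with instant exchange (above 80% keeps pace, below 20% hardly takes part, else lags behind)

Minutes of the meeting on the flask.

The first speaker compared early readings. Left-handed product per equivalent of partner at 5.00 min read 3.02 times as high in gamma as in eta, with the scatter of single readings, although the loadings differ by a factor of 2.00. She argued that the toll accounts for this, since the working loadings of 3.62% and 1.12% stand at a ratio of 3.23.

The second speaker asked for the end state. He said the flask keeps 72.4% of its catalyst, as gamma and beta do, and that its 4.00 equiv of partner lies between their 2.7 equiv and 6 equiv. At 60.0 min, left-handed product read 45.4% in gamma and 51.7% in beta, so he expected the flask's total at 80 min to stand a little above one half.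

The forecast was then put: 57% (54% to 60%), an excess of 82% (77% to 86%), and exchange that hardly takes part. Its author held that “the left-handed substrate is essentially gone by 80 min”.

The flask gave 55.0%, an excess of 83.2%, and exchange that hardly takes part, at 4.4% of the way.

    free catalyst + impurity → spent catalyst (k = 37000 /M/min)
    partner + free catalyst + left-handed substrate → free catalyst + left-handed product (k = 190 /M²/min)
    partner + free catalyst + right-handed substrate → free catalyst + right-handed product (k = 4.30 /M²/min)
    2 racemization catalyst ⇌ resting dimer, settled at all times (K = 4.40 × 10⁷ /M)
    left-handed substrate + racemization catalyst ⇌ right-handed substrate + racemization catalyst, rate k5*[racemization catalyst]*[left-handed substrate] forward; the back reaction follows from the equilibrium constant (k = 690 /M/min)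

In the flask, free catalyst stands at 72.4% and spent catalyst at 27.6% of the catalyst charged, and on that working loading the left-handed step used partner 22 times as fast as the right-handed step at 11.0 min. At 80 min, 2.2% of the left-handed substrate charged remains against 88% of the right-handed. The neighbouring flask charged with 1.2 mol% of free catalyst has a loading below the toll of 1.38%, and at 80 min it holds 0% free catalyst, 100% spent catalyst and a product total of 0.107%.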